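1. The east run left 38% of its E at 15.0 min. I started from that leftover, because the west flask is asked about at the same time.

common to all: D 0.83 mM (held)
- west: E 10 mM; the very flask that is asked about, followed so far
- east: E 6.7 mM; run made earlier
- flask: E 10 mM; time 15 min

| run | time / min | Q / % | E / % |
|---|---|---|---|
| west | 0.500 | 4 | 97 |
| west | 1.00 | 2 | 95 |
| west | 1.50 | 8 | 95 |
| west | 2.00 | 9 | 91 |
| west | 2.50 | 12 | 90 |
| east | 3.00 | 17 | 84 |
| east | 6.00 | 29 | 73 |
| east | 10.0 | 41 | 56 |
| east | 12.0 | 48 | 50 |
| east | 15.0 | 55 | 38 |

(standard deviation of a reading: 2 percentage points)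

- a species is counted by the E in it: one L counts as two
- at the start none of G is dissolved
- what was read earlier has a scatter of 2 percentage points, one standard deviation
- on the list of suspects stand: D <-> G; E + Q -> L; G + Q -> J; E + G -> Q

- how much Q there is at 15 min, in percent of the E charged
- the change that raises the amount of Q at 15 min, in percent of the E charged most ("none" if none brings more than 2 percentage points) (violet / red / none)
- amount of Q at 15 min, in percent of the E charged, after red

- violet: doubling the transfer coefficient of D, all else as stated
- red: doubling the saturation concentration of D, all else as stated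

2. Suppose c_G stays near saturation. Then E + G -> Q removes a fixed fraction of c_E each minute, so the rate is k′ c_E (pseudo-first-order). Integrating gives c_E / c_E(start) = exp(−k′ t). The east leftover therefore gave 0.0645 min⁻¹ for k′, the fraction of c_E lost per minute at steady c_G.

3. East had lost 62.0% of its E and held 55% Q, so I kept 88.7% as Q per E lost.

4. For the west flask, I reckoned from k′ a leftover of 38.0% of E, and so 55.0% Q. Red doubles the saturation concentration of D. On my supposition that doubles c_G and so k′, which squares the reckoned leftover to 14.4% and gives 75.9% Q. Violet doubles the transfer coefficient of D, which does not stand in k′, so I chose red.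

5. The forecast also chose red. It gave 49%, less than my figure, and 77% after red, more than mine. Its ground differed from mine: “the rate is largely limited by D transfer”.

6. The flask gave 52.0% Q and 72.6% after red. Red gained 21 percentage points, violet 2.3 points.

    D ⇌ G, rate k1*(csat - [G]) (kL = 0.0630 s⁻¹)
    E + Q → L (k = 0.0140 L mol⁻¹ s⁻¹)
    G + Q → J (k = 0.0960 L mol⁻¹ s⁻¹)
    E + G → Q (k = 1.30 L mol⁻¹ s⁻¹)

At 15.0 min the west flask held c_G at 0.758 mM against a saturation of 0.83 mM, and E + G -> Q used E 14 times as fast as E + Q -> L. Its leftover of 42% was more than the 38.0% from k′. The same flask read at 1.0 h had 1.9% of its E left, where the east k′ gives 2.09%.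

The data are simulated for substances that don't exist; scatter was added.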